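**Retrosynthetic overview**

1. Feature: both benzene rings of the 2,2'-dioxygenated diphenyl ether carry a 1,3-dibromo pair. In the anisole ring (ring A) the bromines sit ortho and para to the OMe oxygen; in the phenol ring (ring B) they sit ortho and para to the bridging oxygen and meta to OH.
2. 17 ⇐ 16 (S–O cleavage of the ring B mesylate) ⇐ 14 (O–CH3 bond at the ring A hydroxyl).
3. 14 ⇐ 9 + Br2: four C–Br bonds in one flask. The free OH steers ring A; the sulfonylated oxygen of ring B is silenced, so the bridging oxygen steers ring B.
4. 9 ⇐ 8 (O–benzyl) ⇐ 6 (O–Ms) ⇐ 3 (C–CHO to C–OH, Baeyer–Villiger) ⇐ 1 + 2 (diaryl ether C–O bond by SNAr).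
5. No ring is formed. Ring A comes from 1 and ring B from 2, so the two outer oxygens are told apart from the first step.

Key step: step 5

Remark: molecular bromine without a catalyst is assumed to stop after ring A, so the one-flask bromination is run in two stages and FeBr3 is added for ring B.

**Route**

Step 1
Reactants: 1 2-(benzyloxy)phenol; 2 2-fluorobenzaldehyde
Product: 3 2-[2-(benzyloxy)phenoxy]benzaldehyde
Conditions: K2CO3, DMF, 120 °C
Reagents that add atoms: none
Why: Nucleophilic aromatic substitution by addition–elimination: the ortho formyl group activates the C–F carbon toward the phenoxide of 1 and fluoride is the best leaving group for this mechanism, so the diaryl ether forms with benzyl on the ring A oxygen and the formyl group as the latent hydroxyl of ring B.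

Step 2
Reactants: 3 2-[2-(benzyloxy)phenoxy]benzaldehyde; 4 3-chloroperoxybenzoic acid (mCPBA)
Product: 6 2-[2-(benzyloxy)phenoxy]phenol, via aryl formate 5 (not isolated)
Conditions: mCPBA, CH2Cl2, 0 °C to rt; then K2CO3 (cat.), MeOH, rt
Reagents that add atoms: 3-chloroperoxybenzoic acid, OOC(=O)c1cccc(Cl)c1
Why: Baeyer–Villiger (Dakin-type) oxidation: in the Criegee adduct the aryl group carrying the ortho aryloxy donor should migrate in preference to hydride, and the resulting formate 5 is transesterified by methanol under mild base while the benzyl ether and the diaryl ether are untouched.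

Step 3
Reactants: 6 2-[2-(benzyloxy)phenoxy]phenol; 7 methanesulfonyl chloride
Product: 8 2-[2-(benzyloxy)phenoxy]phenyl methanesulfonate
Conditions: MsCl, Et3N, CH2Cl2, 0 °C
Reagents that add atoms: methanesulfonyl chloride, CS(=O)(=O)Cl
Why: O-sulfonylation of a phenol with a sulfonyl chloride and a tertiary amine is general, and the only free hydroxyl in 6 is the one on ring B, so the mask is placed without any selectivity question.

Step 4
Reactants: 8 2-[2-(benzyloxy)phenoxy]phenyl methanesulfonate
Product: 9 2-(2-hydroxyphenoxy)phenyl methanesulfonate
Conditions: H2 (1 atm), 10% Pd/C, EtOAc, rt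
Reagents that add atoms: none
Why: Catalytic hydrogenolysis cleaves the benzylic C–O bond, whereas aryl methanesulfonates and diaryl ethers are inert to hydrogen on Pd/C at ambient pressure, so only the ring A hydroxyl is set free.

Step 5
Reactants: 9 2-(2-hydroxyphenoxy)phenyl methanesulfonate; 10 bromine
Product: 14 3,5-dibromo-2-(3,5-dibromo-2-hydroxyphenoxy)phenyl methanesulfonate, via ring A monobromide 11 (not isolated), via ring A dibromide 12 (not isolated), via tribromide 13 (not isolated)
Conditions: Br2 (2.05 equiv), CH2Cl2, −10 °C to rt; then FeBr3 (0.2 equiv), Br2 (2.2 equiv), 0 to 40 °C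
Reagents that add atoms: bromine, BrBr
Why: All four C–Br bonds form by ordinary arenium-ion (SEAr) bromination, the closest known reactions being the ortho,para-dibromination of phenols and the bromination of O-acylated or O-sulfonylated catechol monoethers para to the ether oxygen; no ring is closed and no stereocentre is formed. In the first stage ring A should react alone, because its free hydroxyl is by far the strongest donor in the molecule, and it should take bromine para and then ortho to OH (11, then 12); the competing site para to the bridging oxygen is served only by an aryloxy lone pair shared with the electron-poor ring B, and low temperature in a non-polar solvent further favours attack next to OH. In ring B the sulfonyl group removes the donor power of its own oxygen, so the bridging oxygen is the only activating group and should send the third bromine para (13) and the fourth ortho to itself; both sites are meta to the sulfonate, which is why FeBr3 is added for this stage. Over-bromination should be held back because each of the two C–H positions left on ring A is flanked by two substituents and is meta to the hydroxyl, the ring B positions ortho and para to the sulfonate have no donor behind them, and total bromine is kept near four equivalents. The mesylate is preferred to a carboxylate ester because it lends its para position almost no resonance help, does not migrate to the neighbouring phenol and survives HBr and FeBr3.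

Step 6
Reactants: 14 3,5-dibromo-2-(3,5-dibromo-2-hydroxyphenoxy)phenyl methanesulfonate; 15 iodomethane
Product: 16 3,5-dibromo-2-(3,5-dibromo-2-methoxyphenoxy)phenyl methanesulfonate
Conditions: MeI, K2CO3, acetone, rt to 40 °C
Reagents that add atoms: iodomethane, CI
Why: Williamson O-methylation: the acidic ortho,para-dibrominated phenol is deprotonated by K2CO3 and alkylated by MeI in an SN2 step, and since the ring B oxygen is still sulfonylated the methyl group can only go onto the ring A oxygen.

Step 7
Reactants: 16 3,5-dibromo-2-(3,5-dibromo-2-methoxyphenoxy)phenyl methanesulfonate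
Product: 17 3,5-dibromo-2-(3,5-dibromo-2-methoxyphenoxy)phenol
Conditions: NaOH (2 M aq.), 1,4-dioxane, 60 °C; then 1 M HCl
Reagents that add atoms: none
Why: Alkaline hydrolysis of an aryl methanesulfonate (attack at sulfur or sulfene elimination) should be fast because the leaving dibrominated aryloxide is well stabilised, while the aryl bromides, the methyl ether and the unactivated diaryl ether are stable to aqueous hydroxide at this temperature.

**Compound list**

1 | 2-(benzyloxy)phenol | Oc1ccccc1OCc1ccccc1 | starting material
2 | 2-fluorobenzaldehyde | O=Cc1ccccc1F | starting material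
3 | 2-[2-(benzyloxy)phenoxy]benzaldehyde | O=Cc1ccccc1Oc1ccccc1OCc1ccccc1 | intermediate
4 | 3-chloroperoxybenzoic acid (mCPBA) | OOC(=O)c1cccc(Cl)c1 | starting material
5 | 2-[2-(benzyloxy)phenoxy]phenyl formate | O=COc1ccccc1Oc1ccccc1OCc1ccccc1 | intermediate (not isolated)
6 | 2-[2-(benzyloxy)phenoxy]phenol | Oc1ccccc1Oc1ccccc1OCc1ccccc1 | intermediate
7 | methanesulfonyl chloride | CS(=O)(=O)Cl | starting material
8 | 2-[2-(benzyloxy)phenoxy]phenyl methanesulfonate | CS(=O)(=O)Oc1ccccc1Oc1ccccc1OCc1ccccc1 | intermediate
9 | 2-(2-hydroxyphenoxy)phenyl methanesulfonate | CS(=O)(=O)Oc1ccccc1Oc1ccccc1O | intermediate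
10 | bromine | BrBr | starting material
11 | 2-(5-bromo-2-hydroxyphenoxy)phenyl methanesulfonate | CS(=O)(=O)Oc1ccccc1Oc1cc(Br)ccc1O | intermediate (not isolated)
12 | 2-(3,5-dibromo-2-hydroxyphenoxy)phenyl methanesulfonate | CS(=O)(=O)Oc1ccccc1Oc1cc(Br)cc(Br)c1O | intermediate (not isolated)
13 | 5-bromo-2-(3,5-dibromo-2-hydroxyphenoxy)phenyl methanesulfonate | CS(=O)(=O)Oc1cc(Br)ccc1Oc1cc(Br)cc(Br)c1O | intermediate (not isolated)
14 | 3,5-dibromo-2-(3,5-dibromo-2-hydroxyphenoxy)phenyl methanesulfonate | CS(=O)(=O)Oc1cc(Br)cc(Br)c1Oc1cc(Br)cc(Br)c1O | intermediate
15 | iodomethane | CI | starting material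
16 | 3,5-dibromo-2-(3,5-dibromo-2-methoxyphenoxy)phenyl methanesulfonate | CS(=O)(=O)Oc1cc(Br)cc(Br)c1Oc1cc(Br)cc(Br)c1OC | intermediate
17 | 3,5-dibromo-2-(3,5-dibromo-2-methoxyphenoxy)phenol | COc1c(Br)cc(Br)cc1Oc1c(O)cc(Br)cc1Br | target

**Step count**

Total step count: 7. Longest linear sequence: 7 steps (1 → 3 → 6 → 8 → 9 → 14 → 16 → 17).

**Steps most likely to fail**

Step 5. Positional control may be lost in the later substitutions. Once ring B carries one bromine, attack para to the sulfonate oxygen or at a flanked position of ring A may compete with attack ortho to the bridging oxygen. The second bromination of ring A may also go in part para to the bridging oxygen. The fallback gives up late bromination and carries all four bromines in on the two rings; it sets out from 2 and comes back to the route at 17. Compound 2 would be dibrominated with NBS in concentrated H2SO4 at 60 °C, where the fluorine (ortho/para) and the formyl group (meta) direct to the same carbons, through 5-bromo-2-fluorobenzaldehyde F1 to 3,5-dibromo-2-fluorobenzaldehyde F2. Purchased 3,5-dibromo-2-methoxybenzaldehyde F3 would be oxidised with mCPBA through 3,5-dibromo-2-methoxyphenyl formate F4 and methanolysed (K2CO3 cat., MeOH) to 3,5-dibromo-2-methoxyphenol F5. SNAr of F5 on F2 (K2CO3, DMF, 90 °C) would give 3,5-dibromo-2-(3,5-dibromo-2-methoxyphenoxy)benzaldehyde F6. A second Baeyer–Villiger oxidation through 3,5-dibromo-2-(3,5-dibromo-2-methoxyphenoxy)phenyl formate F7, followed by methanolysis, would give 17 directly.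

Step 6. The flanked, weakly nucleophilic phenoxide may alkylate slowly, and under base the sulfonyl group may be transferred to the neighbouring phenoxide or be cleaved. The fallback sets out from 14 and comes back at 16. It replaces the phenoxide alkylation by a Mitsunobu etherification (MeOH, PPh3, diisopropyl azodicarboxylate, THF, 0 °C to rt), in which the acidic phenol acts as the pronucleophile under neutral conditions and no free base is present.

Step 2. Hydride instead of aryl migration in the Criegee adduct would lead to over-oxidation to the carboxylic acid, and the oxidation of the aldehyde may stall. The fallback sets out from 1 and comes back at 6, bypassing the aldehyde. An Ullmann-type coupling of 1 with purchased 1-bromo-2-(methoxymethoxy)benzene F8 (CuI, picolinic acid, K3PO4, DMSO, 90 °C) would give 1-(benzyloxy)-2-[2-(methoxymethoxy)phenoxy]benzene F9. Acid methanolysis of the acetal (HCl, MeOH, 40 °C), which leaves the benzyl ether intact, would then give 6.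

**Further compounds**

F1 | step 5 | 5-bromo-2-fluorobenzaldehyde | O=Cc1cc(Br)ccc1F
F2 | step 5 | 3,5-dibromo-2-fluorobenzaldehyde | O=Cc1cc(Br)cc(Br)c1F
F3 | step 5 | 3,5-dibromo-2-methoxybenzaldehyde (purchased) | COc1c(Br)cc(Br)cc1C=O
F4 | step 5 | 3,5-dibromo-2-methoxyphenyl formate | COc1c(Br)cc(Br)cc1OC=O
F5 | step 5 | 3,5-dibromo-2-methoxyphenol | COc1c(Br)cc(Br)cc1O
F6 | step 5 | 3,5-dibromo-2-(3,5-dibromo-2-methoxyphenoxy)benzaldehyde | COc1c(Br)cc(Br)cc1Oc1c(Br)cc(Br)cc1C=O
F7 | step 5 | 3,5-dibromo-2-(3,5-dibromo-2-methoxyphenoxy)phenyl formate | COc1c(Br)cc(Br)cc1Oc1c(Br)cc(Br)cc1OC=O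
F0 | step 6 | none | none
F8 | step 2 | 1-bromo-2-(methoxymethoxy)benzene (purchased) | COCOc1ccccc1Br
F9 | step 2 | 1-(benzyloxy)-2-[2-(methoxymethoxy)phenoxy]benzene | COCOc1ccccc1Oc1ccccc1OCc1ccccc1
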